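At 30% conversion of the starting material, this flask is asked what holds its catalyst and how its rate answers to the charges.

starting material 0.85 M; partner 0.935 M; free catalyst 21 mM

    partner + free catalyst ⇌ catalyst intermediate A (K1 = 0.40 L mol⁻¹, k1 = 0.72 L mol⁻¹ s⁻¹)
    starting material + catalyst intermediate A ⇌ catalyst intermediate B (K2 = 2.8 L mol⁻¹, k2 = 47 L mol⁻¹ s⁻¹)
    catalyst intermediate B → catalyst intermediate C (k3 = 9.0 s⁻¹)
    catalyst intermediate C → free catalyst + target (k4 = 1.7 s⁻¹)
    partner → decomposed reagent (k5 = 0.014 s⁻¹)

1. the form that holds most of the catalyst when 30% of the starting material are converted (catalyst intermediate C / catalyst intermediate A / catalyst intermediate B / free catalyst)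
2. its share of the catalyst then
3. apparent order in free catalyst when 30% of the starting material are converted (percent change of the rate of making target for one percent more free catalyst charged)
4. apparent order in partner when 30% of the starting material are converted (percent change of the rate of making target for one percent more partner charged)
5. factor on the rate of making target when 30% of the starting material are converted if free catalyst is charged twice over

**Catalyst round.** At that moment [starting material] is 0.595 M and target stands at 0.255 M. Catalyst intermediate A goes forward with 9.76 s⁻¹, which is step 2 thinned by the falling back of catalyst intermediate B, and so 84.4% of partner bindings lead on to target. Each round then costs the catalyst a stay of 0.802 s in bound forms, longest in catalyst intermediate C. With the bound forms made as fast as they are used, the rate of making target is κ[partner]/(1 + β[partner]), where κ = 0.01277 s⁻¹ and β = 0.487 L mol⁻¹.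

**Waste ratio.** Partner also decomposes, at k5[partner], and the constant 0.014 s⁻¹ exceeds κ. Dividing the two rates removes time: decomposition per target made is k5(1 + β[partner])/κ. With [partner] taken at charge less target, 0.680 M, this gives 1.46, the moles of partner decomposed per mole of target made, here called the waste ratio. Held at that value, the ratio makes the integral a straight line in target that needs no clock: 0.935 M less 0.255 M consumed and less 0.372 M decomposed leaves a reckoned 0.308 M of partner.

**Reckoned answers.** That [partner] gives free catalyst as the resting state, with a share of 87.0%. The comparison is at fixed conversion, so extra catalyst lowers the waste ratio and saves partner, and the order in free catalyst comes to 2.05. Extra partner lands on a small remainder, though it raises the waste ratio a little, which gives an order of 2.28. A doubled catalyst charge brings the ratio to 0.730 and partner to 0.494 M, a factor of 2.98 on the rate.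

**The forecast.** The forecast gave free catalyst at 86%, orders of 1.9 and 2.2 and a factor of 2.85, somewhat under the orders and factor reckoned here, on the ground that “more catalyst gets there sooner with more partner surviving”.

**The result.** The flask reaches that conversion at 43.6 s with free catalyst at 86.2% and catalyst intermediate C next at 10.2%. Its orders are 1.9 and 2.2, and its factor is 2.86.

**Largest effect.** Among the steps taken away in turn, the turning of partner into decomposed reagent has the largest single effect on the rate at that conversion. With the waste ratio of 1.46 set to zero, the reckoning leaves 0.680 M of partner, and the rate law then gives 1.91 times the rate. The run without that step gives 1.80 times the rate, with orders falling to 1.0 in free catalyst and 1.0 in partner.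

(The numbers of this flask come from no measurement, and the outcome is calculated.)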